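**Retrosynthetic overview**
- The C3–Br bond is cut last: the target 16 comes from 2,6-dibromo-1-methylindole 14 by electrophilic bromination at the only free pyrrole carbon.
- Key disconnection N1–C2: in the pyrrole ring, C2 is bonded to both N1 and a bromine. It is therefore traced back to the CBr2 terminus of the ortho-(2,2-dibromovinyl)-N-methylaniline 12; one vinylic bromide is exchanged for N1 and the other stays on C2.
- 12 comes from aniline 7 by mono-N-methylation (benzotriazole aminal, then NaBH4). 7 comes from nitroarene 4 by SnCl2 reduction, and 4 from 4-bromo-2-nitrobenzaldehyde 1 and CBr4 by Ramirez olefination. The bromine para to the aldehyde carbon in 1 becomes C6–Br.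
- Ring order: the benzene ring is bought with 1; the pyrrole ring is the only ring formed, in step 5.

Key step: step 5

Remark on the chemistry: the target is achiral and has no stereogenic double bond, so no step has to control configuration. The aldehyde carbon of 1 becomes C3, the carbon of 2 becomes C2, the nitro nitrogen becomes N1 and the carbon of 9 becomes the N-methyl group. The ring closure is run with a palladium–tri-tert-butylphosphine catalyst, because that system is the one established for closing free and N-alkyl ortho-(gem-dibromovinyl)anilines to 2-bromoindoles.

**Step 1**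
Reactants: 1 4-bromo-2-nitrobenzaldehyde; 2 carbon tetrabromide
Product: 4 4-bromo-1-(2,2-dibromovinyl)-2-nitrobenzene, via dibromomethylene ylide 3 (not isolated)
Conditions: PPh3 (4 equiv), CBr4 (2 equiv), CH2Cl2, 0 °C
Reagents that add atoms: carbon tetrabromide, BrC(Br)(Br)Br
Why: Ramirez gem-dibromoolefination (first stage of the Corey–Fuchs sequence), in which the ylide 3 formed from PPh3 and CBr4 undergoes a Wittig reaction with the electron-poor aldehyde at 0 °C, conditions under which the nitro group and the aryl bromide are inert.

**Step 2**
Reactants: 4 4-bromo-1-(2,2-dibromovinyl)-2-nitrobenzene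
Product: 7 5-bromo-2-(2,2-dibromovinyl)aniline, via nitrosoarene 5 (not isolated), via N-arylhydroxylamine 6 (not isolated)
Conditions: SnCl2·2H2O (5 equiv), EtOH, 70 °C; aq. NaHCO3 work-up
Reagents that add atoms: none
Why: Chemoselective nitro-to-amine reduction with SnCl2, which proceeds by stepwise electron and proton transfer through nitroso compound 5 and hydroxylamine 6 and, unlike catalytic hydrogenation, should leave the vinylic and aryl C–Br bonds intact.

**Step 3**
Reactants: 7 5-bromo-2-(2,2-dibromovinyl)aniline; 8 1H-benzotriazole; 9 formaldehyde
Product: 10 N-(1H-benzotriazol-1-ylmethyl)-5-bromo-2-(2,2-dibromovinyl)aniline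
Conditions: 1H-benzotriazole (1.0 equiv), 37% aq. HCHO (1.0 equiv), EtOH, rt; product collected by filtration
Reagents that add atoms: formaldehyde, C=O; 1H-benzotriazole, c1ccc2[nH]nnc2c1
Why: Three-component Mannich-type condensation of an arylamine, formaldehyde and benzotriazole, which should stop at the mono-aminomethyl stage because one equivalent of formaldehyde is used and the sparingly soluble 1:1:1 adduct crystallises from ethanol.

**Step 4**
Reactants: 10 N-(1H-benzotriazol-1-ylmethyl)-5-bromo-2-(2,2-dibromovinyl)aniline
Product: 12 5-bromo-2-(2,2-dibromovinyl)-N-methylaniline, via N-methylidene imine 11 (not isolated)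
Conditions: NaBH4 (3 equiv), THF, reflux; aq. NaOH wash
Reagents that add atoms: none
Why: Reductive cleavage of the benzotriazole aminal, in which benzotriazolide departs to give the N-methylidene species 11 that borohydride reduces to the N-methyl group (an imine reduction), so exactly one methyl is delivered while NaBH4 alone does not reduce vinylic or aryl bromides.

**Step 5**
Reactants: 12 5-bromo-2-(2,2-dibromovinyl)-N-methylaniline
Product: 14 2,6-dibromo-1-methylindole, via azapalladacycle 13 (not isolated)
Conditions: Pd(P(t-Bu)3)2 (5 mol%), K3PO4 (2 equiv), toluene, 100 °C, argon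
Reagents that add atoms: none
Why: Zerovalent palladium inserts into the vinylic C–Br bond that lies cis to the arene, the neighbouring N-methylamino group binds and is deprotonated by phosphate to give the six-membered divalent-palladium azapalladacycle 13, and C–N reductive elimination forms N1–C2 and returns the catalyst. The closest known reaction type is the intramolecular Buchwald–Hartwig-type vinylic amination of ortho-(gem-dibromovinyl)anilines to 2-bromoindoles. The pyrrole ring closes by ring contraction of the palladacycle, formally a 5-endo closure at the vinylic carbon that becomes C2; only the bromide cis to the arene is within reach of nitrogen, so the trans bromide is retained as the C2 substituent. No stereocentre is formed. The step needs selectivity among the vinylic, the aryl C6 and the product C2 bromides: the electron-poor 1,1-dibromoalkene should undergo oxidative addition fastest and is trapped intramolecularly, whereas with the bulky P(t-Bu)3 ligand insertion into the C6–Br and product C2–Br bonds is reversible and finds no coupling partner under the weak phosphate base.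

**Step 6**
Reactants: 14 2,6-dibromo-1-methylindole; 15 N-bromosuccinimide
Product: 16 2,3,6-tribromo-1-methylindole
Conditions: NBS (1.0 equiv), DMF, 0 °C, dark
Reagents that add atoms: N-bromosuccinimide, O=C1CCC(=O)N1Br
Why: Electrophilic aromatic substitution with NBS at C3, the only unsubstituted pyrrole carbon and the most nucleophilic (enamine-like) site of the indole, with one equivalent at 0 °C in the dark to spare the bromine-deactivated benzene ring and the N-methyl group.

**Compound list**
1 | 4-bromo-2-nitrobenzaldehyde | O=Cc1ccc(Br)cc1[N+](=O)[O-] | starting material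
2 | carbon tetrabromide | BrC(Br)(Br)Br | starting material
3 | (dibromomethylene)triphenylphosphorane, formed in the flask | BrC(Br)=P(c1ccccc1)(c1ccccc1)c1ccccc1 | intermediate
4 | 4-bromo-1-(2,2-dibromovinyl)-2-nitrobenzene | O=[N+]([O-])c1cc(Br)ccc1C=C(Br)Br | intermediate
5 | 4-bromo-1-(2,2-dibromovinyl)-2-nitrosobenzene, formed in the flask | O=Nc1cc(Br)ccc1C=C(Br)Br | intermediate
6 | N-[5-bromo-2-(2,2-dibromovinyl)phenyl]hydroxylamine, formed in the flask | ONc1cc(Br)ccc1C=C(Br)Br | intermediate
7 | 5-bromo-2-(2,2-dibromovinyl)aniline | Nc1cc(Br)ccc1C=C(Br)Br | intermediate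
8 | 1H-benzotriazole | c1ccc2[nH]nnc2c1 | starting material
9 | formaldehyde | C=O | starting material
10 | N-(1H-benzotriazol-1-ylmethyl)-5-bromo-2-(2,2-dibromovinyl)aniline | BrC(Br)=Cc1ccc(Br)cc1NCn1nnc2ccccc21 | intermediate
11 | 5-bromo-2-(2,2-dibromovinyl)-N-methylideneaniline, formed in the flask | C=Nc1cc(Br)ccc1C=C(Br)Br | intermediate
12 | 5-bromo-2-(2,2-dibromovinyl)-N-methylaniline | CNc1cc(Br)ccc1C=C(Br)Br | intermediate
13 | six-membered azapalladacycle, formed in the flask: divalent palladium bonded to the anilide nitrogen and to the bromovinyl carbon, with P(t-Bu)3 on palladium written as a separate component | CN1[Pd]C(Br)=Cc2ccc(Br)cc21.CC(C)(C)P(C(C)(C)C)C(C)(C)C | intermediate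
14 | 2,6-dibromo-1-methylindole | Cn1c(Br)cc2ccc(Br)cc21 | intermediate
15 | N-bromosuccinimide | O=C1CCC(=O)N1Br | starting material
16 | 2,3,6-tribromo-1-methylindole | Cn1c(Br)c(Br)c2ccc(Br)cc21 | target

Total step count: 6
Longest linear sequence: 6 steps (1 to 16)

**Steps most likely to fail**

Step 5 (key closure). The catalyst may be diverted: palladium may insert into the vinylic bromide trans to the arene, which cannot close, or the aryl C6–Br and product C2–Br bonds may be used productively in intermolecular amination by unreacted 12, giving oligomers and debrominated material. The fallback sets out from aniline 7 and rejoins the route at 14, closing the same N1–C2 bond without a transition metal through an acidified nitrogen. Mesylation (MsCl, pyridine, CH2Cl2, 0 °C) should give N-[5-bromo-2-(2,2-dibromovinyl)phenyl]methanesulfonamide F1. Cs2CO3 in DMF at 80 °C should deprotonate the sulfonamide, which then displaces one vinylic bromide in the known base-promoted closure of N-sulfonyl ortho-(gem-dibromovinyl)anilines, to give 2,6-dibromo-1-(methylsulfonyl)indole F2. TBAF in THF at reflux should remove the sulfonyl group to give 2,6-dibromo-1H-indole F3, which is methylated at once (NaH, MeI, DMF, 0 °C) to 14.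

Step 4 (reductive cleavage of the aminal). The aminal may revert to primary aniline 7 before hydride is delivered, or the hindered, weakly donating nitrogen may expel benzotriazolide too slowly, so that reduction stalls or returns mixtures of 7 and 12. The fallback sets out from aniline 7 and rejoins at 12 by a protect–alkylate–deprotect sequence on a nitrogen that has only one N–H. TFAA with pyridine in CH2Cl2 at 0 °C should give N-[5-bromo-2-(2,2-dibromovinyl)phenyl]-2,2,2-trifluoroacetamide F4. MeI and K2CO3 in DMF at rt should give N-[5-bromo-2-(2,2-dibromovinyl)phenyl]-2,2,2-trifluoro-N-methylacetamide F5. K2CO3 in MeOH/H2O at rt should cleave the trifluoroacetyl group to give 12.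

Step 1 (olefination). The ylide may be consumed unproductively (moisture, or slow redox reaction of phosphine and bromophosphonium species with the ortho-nitro group on warming), and product may be lost in the separation from the phosphorus by-products. The fallback sets out from aldehyde 1 and rejoins at 4 by a phosphorus-free route. Hydrazine hydrate in EtOH at rt should give (E)-(4-bromo-2-nitrobenzylidene)hydrazine F6. CBr4 with catalytic CuCl and aqueous ammonia in DMSO at rt (the copper-catalysed olefination of N-unsubstituted hydrazones with polyhaloalkanes) should convert the C=N–NH2 unit into C=CBr2 with loss of nitrogen, giving 4.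

**Further compounds**
F1 | step 5 | N-[5-bromo-2-(2,2-dibromovinyl)phenyl]methanesulfonamide | CS(=O)(=O)Nc1cc(Br)ccc1C=C(Br)Br
F2 | step 5 | 2,6-dibromo-1-(methylsulfonyl)indole | CS(=O)(=O)n1c(Br)cc2ccc(Br)cc21
F3 | step 5 | 2,6-dibromo-1H-indole | Brc1cc2ccc(Br)cc2[nH]1
F4 | step 4 | N-[5-bromo-2-(2,2-dibromovinyl)phenyl]-2,2,2-trifluoroacetamide | O=C(Nc1cc(Br)ccc1C=C(Br)Br)C(F)(F)F
F5 | step 4 | N-[5-bromo-2-(2,2-dibromovinyl)phenyl]-2,2,2-trifluoro-N-methylacetamide | CN(C(=O)C(F)(F)F)c1cc(Br)ccc1C=C(Br)Br
F6 | step 1 | (E)-(4-bromo-2-nitrobenzylidene)hydrazine | N/N=C/c1ccc(Br)cc1[N+](=O)[O-]
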